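In the epsilon run 30.6% of the solid substrate still lies undissolved at 30.0 h, and in the eta run 37.3%, yet product climbs ever more slowly in both. Undissolved solid remains in both runs, so for the next run we ask what extra partner buys.

the same everywhere: solid substrate 0.11 M

| charge | partner | initiator | remark | time |
|---|---|---|---|---|
| epsilon | 0.099 M | 12 mM | run made earlier |  |
| zeta | 0.099 M | 30 mM | run made earlier |  |
| eta | 0.061 M | 10 mM | run made earlier |  |
| ochre | 0.300 M | 10 mM |  | 2.5 d |
| teal | 0.0990 M | 10 mM |  | 2.5 d |
| red | 0.0600 M | 20 mM |  | 2.5 d |
| violet | 0.0250 M | 10 mM |  | 2.5 d |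

| run | time / h | product / % | solid substrate / % |
|---|---|---|---|
| epsilon | 2.50 | 3.9 | 89.3 |
| epsilon | 8.00 | 9.7 | 68.7 |
| epsilon | 15.0 | 16.2 | 50.2 |
| epsilon | 20.0 | 18.9 | 39.8 |
| epsilon | 30.0 | 20.7 | 30.6 |
| zeta | 2.50 | 0.3 | 89.3 |
| zeta | 8.00 | 0 | 66.9 |
| zeta | 15.0 | 7.9 | 39.1 |
| zeta | 20.0 | 12.3 | 23.8 |
| zeta | 30.0 | 15.1 | 7.6 |
| eta | 2.50 | 3.4 | 90.1 |
| eta | 5.00 | 6.0 | 80.2 |
| eta | 8.00 | 9.1 | 69.7 |
| eta | 15.0 | 13.5 | 53.1 |
| eta | 30.0 | 17.1 | 37.3 |

(each reading ± 0.5 percentage points)

- percent here means solid substrate units held: one ended chains counts as two
- solid substrate is a solid; its amount is given per volume of the solution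
- candidate steps: partner + first chain carrier <-> product + second chain carrier; starting material + second chain carrier -> by-product + first chain carrier; solid substrate <-> starting material; 2 first chain carrier -> ended chains; starting material + initiating radical -> capped initiator + first chain carrier; initiator -> 2 initiating radical; partner -> decomposed reagent
- at the start none of the solid substrate is in solution
- what has only dissolved of solid substrate counts as not reacted

- all flasks from highest to lowest amount of product, in percent of the solid substrate charged, at 2.5 d (ochre / teal / red / violet)
- the amount of product, in percent of the solid substrate charged of the flask you put first, at 2.5 d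
- the amount of product, in percent of the solid substrate charged of the flask you put last, at 2.5 d

We divide [product] times [product] at the last reading by the charged [partner], taking those readings as close to the stall:

eta: 5.80 mM
epsilon: 5.24 mM

Their mean, 5.52 mM, is our stall quotient Q, read with the scatter of the readings. The zeta run, with 30 mM of initiator, reads 15.1% at 30.0 h, less than epsilon's 20.7%, so we credit red's extra initiator with no gain. The square root of Q times the charged [partner] then gives our own reckoning:

ochre: 40.7 mM, or 37.0%
teal: 21.2%
red: 16.5%
violet: 11.7 mM, or 10.7%

Reckoned by what does not become product, 86.4% of ochre's partner misses it, against 53.0% of violet's. We would therefore charge ochre's partner for the amount of product, and leave the initiator at 10 mM.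

The forecast gave ochre > teal > red > violet, with 36% (27% to 47%) for the first and 11% (7% to 15%) for the last, holding that “product scales roughly as the square root of partner”.

The flasks give ochre > teal > red > violet, with 35.6% in ochre and 10.2% in violet.

    partner + first chain carrier ⇌ product + second chain carrier (K = 0.560, k = 18200 M⁻¹ s⁻¹)
    starting material + second chain carrier → by-product + first chain carrier (k = 3.23 × 10⁶ M⁻¹ h⁻¹)
    solid substrate ⇌ starting material, rate k3*(cs3 - [starting material]) while solid is left; crystals form when [starting material] > cs3 (solubility = 36.0 mM, k = 0.128 h⁻¹)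
    2 first chain carrier → ended chains (k = 4.40 × 10⁸ M⁻¹ s⁻¹)
    starting material + initiating radical → capped initiator + first chain carrier (k = 25800 M⁻¹ s⁻¹)
    initiator → 2 initiating radical (k = 0.129 h⁻¹)
    partner → decomposed reagent (k = 0.0522 h⁻¹)

Initiator has a half-life of 5.37 h, shorter than the 13.3 h of partner, and in ochre initiator is first to run out, with 0.044% left beside 3.1% of the partner at 2.50 d; at 25.0 d ochre holds 35.6% of product. From these results Q is 5.10 mM for ochre and 5.01 mM for violet, both lower than our 5.52 mM.

Take violet's flask with 0.19 M of solid substrate: Q again gives 11.7 mM, which is 6.16% of that charge. The computed flask gives 5.89%.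

The numbers in the tables stem from a simulated flask from invented constants.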